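**Plan**

- Retrosynthetic cuts: first the C8 ester and the C13 methylene, then the O5–C10 ether bond, then C7–C11 of the lactone (back to an O6 diazoacetate and a C7=C8 enol ether), finally the ring bonds C3–C4 and C7–C8.
- Feature used: in the carbocycle C1–C10 the oxygenated pair C5/C6 lies between the ester-bearing sp2 carbon C4 and C7, which is alpha to the C8 oxygen. C3=C4 and the enol form C7=C8 therefore make a cyclodeca-1,5-diene, the formal metathesis product of a cyclobutene (C4–C5–C6–C7) and a cyclohexene (C8–C9–C10–C1–C2–C3).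
- Forward order: cyclobutane by [2+2], then the ten-membered ring by ring expansion (step 4), then the gamma-lactone from O6 (carbenoid cyclopropanation), then the O5–C10 oxepane bridge, last the side chain and the exocyclic methylene.
- Stereochemistry: C5/C6 come from resolved cyclobutene 4. C7 is relayed from C6 through the O6 tether, C10 from C5 by the one-atom bridge, C8 from the shape of the bridged ketone. The side-chain centre comes from a Sharpless epoxidation.

Key step: step 4

Remarks: ring atoms are labelled C1–C10 as in the target (C11–C13 lactone carbons, C15 the ester carbon on C4). "Ring-cis/ring-trans" refers to the two ring bonds at a double bond. It is assumed that the absolute configuration of resolved 4 is assigned by X-ray or VCD analysis before use.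

**Route**

Step 1
Reactants: 1 methyl propiolate; 2 vinylene carbonate
Product: 3 racemic methyl 3-oxo-2,4-dioxabicyclo[3.2.0]hept-6-ene-6-carboxylate
Conditions: hν (300 nm, Pyrex), acetone, 1 (4 equiv), 20 °C, stopped at partial conversion of 2
Reagents that add atoms: none
Why: Triplet-sensitised [2+2] alkyne–alkene photocycloaddition, in which the five-membered carbonate forces the two C–O bonds cis; excess alkyne and partial conversion limit a second addition to the product, which is itself a triplet acceptor.

Step 2
Reactants: 3 racemic cyclobutene carbonate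
Product: 4 methyl (1S,5R)-3-oxo-2,4-dioxabicyclo[3.2.0]hept-6-ene-6-carboxylate
Conditions: preparative SFC, amylose tris(3,5-dimethylphenylcarbamate) phase, CO2/i-PrOH
Reagents that add atoms: none
Why: Chromatographic resolution on a chiral stationary phase, chosen because the small neutral racemate offers no handle for salt formation; it fixes C5 and C6 of the target.

Step 3
Reactants: 5 3-methylanisole
Product: 6 1-methoxy-5-methylcyclohexa-1,4-diene
Conditions: Li, NH3 (l), THF, t-BuOH, −78 → −33 °C; NH4Cl
Reagents that add atoms: none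
Why: Birch reduction, which leaves both donor substituents on the two remaining, unconjugated double bonds (enol ether C8=C3 and trisubstituted C1=C10).

Step 4
Reactants: 4 cyclobutene carbonate; 6 1-methoxy-5-methylcyclohexa-1,4-diene
Product: 8 methyl (5R,6S)-5,6-carbonyldioxy-8-methoxy-10-methylcyclodeca-1(10),3,7-triene-4-carboxylate with ring-cis C3=C4 and ring-trans C7=C8, via tricyclic photoadduct 7 (not isolated)
Conditions: hν (300 nm, Pyrex), acetone–MeCN (1:4), 6 (4 equiv), −20 °C; evaporate; degassed PhMe, 2,6-di-tert-butylpyridine (5 mol %), 150 °C, sealed base-washed tube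
Reagents that add atoms: none
Why: Acetone passes triplet energy to ester 4, whose excited C4=C7 bond adds stepwise (1,4-biradical) to the enol-ether bond C3=C8 of 6 on the face anti to the carbonate, closing the cyclobutane C3–C4–C7–C8 by an intermolecular [2+2] photocycloaddition of the enone–alkene type; the sequence is the known cyclobutene-carboxylate photoaddition followed by thermal cycloreversion to cyclodeca-1,5-dienes. Head-to-tail regiochemistry (C4 to C3, C7 to the methoxy carbon C8) follows the usual preference of excited enoates for electron-rich alkenes and avoids two adjacent quaternary carbons, and the enol ether should outcompete the less electron-rich C1=C10 bond. On heating, the strained central bond C4–C7 of the bicyclo[2.2.0]hexane breaks to an ester-stabilised cyclohexane-1,4-diyl that fragments across C3–C8, so the ten-membered ring is closed by ring expansion (formal retro-[2+2]) and not by end-to-end cyclisation. No new stereocentre survives: the four sp3 centres made in 7 return to sp2 and C5/C6 pass unchanged from 4, so all ring-fusion isomers of 7 converge. The selectivity needed is alkene geometry: fragmentation through the chair diyl inverts one terminus, and the chair that keeps the ester coplanar with the forming C3=C4 bond without an angelate-type clash with C2 should give the ring-cis (E)-enoate and the ring-trans enol ether. The five-membered carbonate makes C5–C6 scission or a following Cope rearrangement pay for a nine-membered dienyl carbonate, and the hindered base protects the enol ether.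

Step 5
Reactants: 8 cyclodecatriene carbonate
Product: 10 (5R,6S)-5-hydroxy C15→O6 lactone of the triene (alpha-alkylidene gamma-lactone), via triene diol 9 (not isolated)
Conditions: K2CO3 (0.3 equiv), MeOH, 0 → 20 °C; then PhMe, 40 °C, reduced pressure (removal of MeOH)
Reagents that add atoms: none
Why: Base-catalysed transesterification: methanolysis of the carbonate frees both hydroxyls and the C6 alkoxide closes the five-membered lactone on the C4 ester (5-exo-trig), whereas O5 could only form a beta-lactone, so O5 and O6 are differentiated without a selective protection.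

Step 6
Reactants: 10 hydroxy lactone
Product: 11 O5-tert-butyldimethylsilyl ether of 10
Conditions: TBSOTf, 2,6-lutidine, CH2Cl2, −78 → −20 °C
Reagents that add atoms: tert-butyldimethylsilyl trifluoromethanesulfonate CC(C)(C)[Si](C)(C)OS(=O)(=O)C(F)(F)F
Why: Silyl ether formation at the only free hydroxyl under hindered-base conditions that leave the enol ether and the lactone intact.

Step 7
Reactants: 11 silyl lactone
Product: 13 methyl (5R,6S)-6-hydroxy-5-(tert-butyldimethylsilyloxy)-8-methoxy-10-methylcyclodeca-1(10),3,7-triene-4-carboxylate, via lithium carboxylate 12 (not isolated)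
Conditions: LiOH·H2O (1.05 equiv), THF–H2O, 0 °C; CO2 to pH 8; evaporate; MeI, DMF, 20 °C
Reagents that add atoms: lithium hydroxide [Li+].[OH-]; iodomethane CI
Why: Lactone saponification followed by SN2 O-methylation of the carboxylate restores the C4 methyl ester and exposes O6–H alone; buffering before evaporation removes the hydroxide that could cause relactonisation or silyl migration.

Step 8
Reactants: 13 hydroxy ester
Product: 15 O6 diazoacetate of 13, via tosylhydrazone ester 14 (not isolated)
Conditions: glyoxylic acid chloride p-toluenesulfonylhydrazone, PhNMe2, CH2Cl2, 0 °C; then Et3N, 0 → 20 °C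
Reagents that add atoms: glyoxylic acid chloride p-toluenesulfonylhydrazone Cc1ccc(cc1)S(=O)(=O)NN=CC(Cl)=O
Why: Acylation by the hydrazone acid chloride and base-induced loss of sulfinate (Bamford–Stevens-type elimination) give the diazo ester without any acid, so the enol ether survives.

Step 9
Reactants: 15 diazoacetate
Product: 16 methoxycyclopropane-fused 12,6-lactone (C11 bonded to C7 and C8; C6, C12 and OMe cis on the cyclopropane; O5-TBS)
Conditions: Rh2(OAc)4 (1 mol %), CH2Cl2, 20 °C, slow addition of 15 to 5 mM
Reagents that add atoms: none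
Why: Intramolecular carbenoid cyclopropanation of an allylic diazoacetate by the electron-rich enol ether; with H6 eclipsing the alkene (allylic strain) the O6 tether reaches only the outer face of C7=C8, so C11 adds syn to O6 and should set C7 as needed for the trans-fused lactone (C8 and C11 are not retained).

Step 10
Reactants: 16 cyclopropane lactone
Product: 19 (5R,6S,7S,10S)-5,10-epoxy-8-oxo 12,6-lactone methyl ester (oxabicyclo[4.4.1] ketone), via silyl keto lactone 17 (not isolated), via hydroxy keto lactone 18 (not isolated)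
Conditions: TFA–CH2Cl2 (1:4), H2O (3 equiv), 0 → 20 °C; NaHCO3 (aq)
Reagents that add atoms: water O
Why: Acid opening of the donor–acceptor alkoxycyclopropane to the gamma-keto lactone, acid cleavage of the silyl ether, then Brønsted-acid transannular hydroalkoxylation (Markovnikov protonation of C1=C10, capture of the C10 cation by O5); the one-atom bridge can only join C5 and C10 on the same side, so C10 is set by C5.

Step 11
Reactants: 19 bridged keto lactone
Product: 20 (5R,6S,7R,8R,10S)-5,10-epoxy-8-hydroxy 12,6-lactone methyl ester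
Conditions: NaBH4, CeCl3·7H2O, MeOH–THF, −78 °C; AcOH
Reagents that add atoms: none
Why: Luche reduction: hydride should add to C8 on the convex face of the bicyclo[4.4.1] ketone, away from the second seven-membered ring and anti to the neighbouring C7–C11 bond, giving H8 cis to H7; low temperature and CeCl3 avoid beta-elimination of the lactone oxygen.

Step 12
Reactants: 21 (E)-2-methylbut-2-en-1-ol
Product: 22 [(2R,3R)-2,3-dimethyloxiran-2-yl]methanol
Conditions: Ti(OiPr)4 (10 mol %), D-(−)-diethyl tartrate (12 mol %), t-BuOOH, 4 Å sieves, CH2Cl2, −20 °C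
Reagents that add atoms: tert-butyl hydroperoxide CC(C)(C)OO
Why: Sharpless asymmetric epoxidation; the D-tartrate delivers oxygen to the face that gives the (2R,3R)-epoxide, whose C2–O bond becomes the tertiary carbinol of the (S)-acid.

Step 13
Reactants: 22 epoxy alcohol
Product: 24 (S)-2-methylbut-3-ene-1,2-diol, via hydroxy selenide 23 (not isolated)
Conditions: PhSeSePh, NaBH4, EtOH, 20 → 78 °C; then THF, H2O2 (30 %), 0 → 40 °C
Reagents that add atoms: none
Why: Epoxide-to-allylic-alcohol transposition: selenolate opens the epoxide at the secondary carbon (SN2) and selenoxide syn-elimination can use only the methyl hydrogens, which gives the vinyl group and leaves the tertiary centre untouched.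

Step 14
Reactants: 24 diol
Product: 26 (S)-2-hydroxy-2-methylbut-3-enoic acid, via hydroxy aldehyde 25 (not isolated)
Conditions: TEMPO (10 mol %), NaOCl (5 mol %), NaClO2, MeCN–phosphate buffer (pH 6.8), 35 °C
Reagents that add atoms: sodium chlorite [Na+].[O-]Cl=O
Why: TEMPO-catalysed oxidation of the primary alcohol with chlorite as terminal oxidant (Anelli/Pinnick type); the tertiary alcohol cannot be oxidised and the mild buffered system avoids glycol cleavage.

Step 15
Reactants: 26 hydroxy acid
Product: 28 (S)-2-methyl-2-(triethylsilyloxy)but-3-enoic acid, via bis-silyl derivative 27 (not isolated)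
Conditions: TESOTf (2.5 equiv), 2,6-lutidine, CH2Cl2, −78 → 0 °C; then MeOH–H2O, 0 °C
Reagents that add atoms: triethylsilyl trifluoromethanesulfonate CC[Si](CC)(CC)OS(=O)(=O)C(F)(F)F
Why: Exhaustive silylation followed by solvolysis of the labile silyl ester leaves the tertiary silyl ether.

Step 16
Reactants: 20 bridged hydroxy lactone; 28 silyloxy acid
Product: 30 8-O-[(S)-2-methyl-2-(triethylsilyloxy)but-3-enoyl] ester of 20, via mixed anhydride 29 (not isolated)
Conditions: 28, 2,4,6-Cl3C6H2COCl, Et3N, THF, 20 °C; then 20, DMAP, PhMe, 40 °C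
Reagents that add atoms: none
Why: Yamaguchi esterification: the mixed anhydride acylates the secondary C8 alcohol with retention at C8, and the acid has no alpha-hydrogen and cannot racemise.

Step 17
Reactants: 30 ester
Product: 33 alpha-methylene lactone (O-triethylsilyl ether of the target), via Mannich base 31 (not isolated), via methiodide 32 (not isolated)
Conditions: LiN(SiMe3)2, THF, −78 °C; CH2=NMe2+ I−, −78 → 0 °C; MeI, THF–MeOH, 20 °C; NaHCO3 (aq), CH2Cl2, 20 °C
Reagents that add atoms: N,N-dimethylmethyleneiminium iodide C=[N+](C)C.[I-]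
Why: Alpha-methylenation by Mannich reaction of the lactone lithium enolate with Eschenmoser's salt, quaternisation and E1cB elimination; the lactone CH2 is the most acidic site and the C8 ester has no alpha-hydrogen.

Step 18
Reactants: 33 silyl ether
Product: 34 target CNP0325750.1
Conditions: HF·pyridine, pyridine, THF, 0 → 20 °C
Reagents that add atoms: none
Why: Buffered fluoride cleavage of the tertiary triethylsilyl ether, which leaves the alpha-methylene lactone, both esters and the bridged ether untouched.

**Compound list**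

1 | methyl propiolate | C#CC(=O)OC | starting material
2 | vinylene carbonate | O=C1OC=CO1 | starting material
3 | methyl 3-oxo-2,4-dioxabicyclo[3.2.0]hept-6-ene-6-carboxylate, racemic cis pair | COC(=O)C1=C[C@@H]2OC(=O)O[C@H]12.COC(=O)C1=C[C@H]2OC(=O)O[C@@H]12 | intermediate
4 | methyl (1S,5R)-3-oxo-2,4-dioxabicyclo[3.2.0]hept-6-ene-6-carboxylate (cis C5/C6 carbonate, ester on C4 of cyclobutene C4=C7) | COC(=O)C1=C[C@@H]2OC(=O)O[C@H]12 | intermediate
5 | 3-methylanisole | COc1cccc(C)c1 | starting material
6 | 1-methoxy-5-methylcyclohexa-1,4-diene | COC1=CCC=C(C)C1 | intermediate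
7 | head-to-tail photoadduct, bicyclo[2.2.0]hexane C3–C4–C7–C8/C4–C5–C6–C7 with cis-fused cyclohexene anti to the carbonate (formed in the flask) | COC(=O)[C@@]12[C@H]3OC(=O)O[C@H]3[C@@H]1[C@@]1(OC)CC(C)=CC[C@H]12 | intermediate
8 | methyl (5R,6S)-5,6-carbonyldioxy-8-methoxy-10-methylcyclodeca-1(10),3,7-triene-4-carboxylate; 3E (ring-cis), 7Z (ring-trans), 1(10)Z | CO/C1=C\[C@@H]2OC(=O)O[C@@H]2/C(C(=O)OC)=C\C/C=C(C)\C1 | intermediate
9 | (5R,6S)-5,6-diol of 8 (formed in the flask) | CO/C1=C\[C@H](O)[C@H](O)/C(C(=O)OC)=C\C/C=C(C)\C1 | intermediate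
10 | (5R,6S)-5-hydroxy triene with C15 carbonyl lactonised on O6 | CO/C1=C\[C@@H]2OC(=O)/C(=C/C/C=C(C)\C1)[C@H]2O | intermediate
11 | O5-tert-butyldimethylsilyl ether of 10 | CO/C1=C\[C@@H]2OC(=O)/C(=C/C/C=C(C)\C1)[C@H]2O[Si](C)(C)C(C)(C)C | intermediate
12 | lithium (5R,6S)-6-hydroxy-5-silyloxy triene-4-carboxylate (formed in the flask) | [Li+].CO/C1=C\[C@H](O)[C@H](O[Si](C)(C)C(C)(C)C)/C(C(=O)[O-])=C\C/C=C(C)\C1 | intermediate
13 | methyl (5R,6S)-6-hydroxy-5-(tert-butyldimethylsilyloxy)-8-methoxy-10-methylcyclodeca-1(10),3,7-triene-4-carboxylate | CO/C1=C\[C@H](O)[C@H](O[Si](C)(C)C(C)(C)C)/C(C(=O)OC)=C\C/C=C(C)\C1 | intermediate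
14 | O6 glyoxylate p-toluenesulfonylhydrazone of 13 (formed in the flask) | CO/C1=C\[C@H](OC(=O)C=NNS(=O)(=O)c2ccc(C)cc2)[C@H](O[Si](C)(C)C(C)(C)C)/C(C(=O)OC)=C\C/C=C(C)\C1 | intermediate
15 | O6 diazoacetate of 13 | CO/C1=C\[C@H](OC(=O)C=[N+]=[N-])[C@H](O[Si](C)(C)C(C)(C)C)/C(C(=O)OC)=C\C/C=C(C)\C1 | intermediate
16 | cyclopropane-fused 12,6-lactone: C11 bridges C7 and C8, C8 bears OMe, C7–C11 syn to O6, O5-TBS | CO[C@@]12C/C(C)=C\C/C=C(C(=O)OC)\[C@@H](O[Si](C)(C)C(C)(C)C)[C@H]3OC(=O)[C@H]1[C@H]23 | intermediate
17 | (5R,6S,7S)-8-oxo trans-fused 12,6-lactone, O5-TBS, 1(10)Z,3E-diene (formed in the flask) | O=C1C/C(C)=C\C/C=C(C(=O)OC)\[C@@H](O[Si](C)(C)C(C)(C)C)[C@H]2OC(=O)C[C@H]12 | intermediate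
18 | 5-hydroxy analogue of 17 (formed in the flask) | O=C1C/C(C)=C\C/C=C(C(=O)OC)\[C@@H](O)[C@H]2OC(=O)C[C@H]12 | intermediate
19 | (5R,6S,7S,10S)-5,10-epoxy-8-oxo 12,6-lactone methyl ester | O=C1C[C@]2(C)CCC=C(C(=O)OC)[C@@H](O2)[C@H]2OC(=O)C[C@@H]21 | intermediate
20 | (5R,6S,7R,8R,10S)-5,10-epoxy-8-hydroxy 12,6-lactone methyl ester | O[C@@H]1C[C@]2(C)CCC=C(C(=O)OC)[C@@H](O2)[C@H]2OC(=O)C[C@@H]21 | intermediate
21 | (E)-2-methylbut-2-en-1-ol | C/C=C(\C)CO | starting material
22 | [(2R,3R)-2,3-dimethyloxiran-2-yl]methanol | C[C@H]1O[C@]1(C)CO | intermediate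
23 | (2R,3S)-2-methyl-3-(phenylselanyl)butane-1,2-diol (formed in the flask) | C[C@H]([Se]c1ccccc1)[C@](C)(O)CO | intermediate
24 | (S)-2-methylbut-3-ene-1,2-diol | C=C[C@](C)(O)CO | intermediate
25 | (S)-2-hydroxy-2-methylbut-3-enal (formed in the flask) | C=C[C@](C)(O)C=O | intermediate
26 | (S)-2-hydroxy-2-methylbut-3-enoic acid | C=C[C@](C)(O)C(=O)O | intermediate
27 | triethylsilyl (S)-2-methyl-2-(triethylsilyloxy)but-3-enoate (formed in the flask) | C=C[C@](C)(O[Si](CC)(CC)CC)C(=O)O[Si](CC)(CC)CC | intermediate
28 | (S)-2-methyl-2-(triethylsilyloxy)but-3-enoic acid | C=C[C@](C)(O[Si](CC)(CC)CC)C(=O)O | intermediate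
29 | mixed anhydride of 28 and 2,4,6-trichlorobenzoic acid (formed in the flask) | C=C[C@](C)(O[Si](CC)(CC)CC)C(=O)OC(=O)c1c(Cl)cc(Cl)cc1Cl | intermediate
30 | 8-O-[(S)-2-methyl-2-(triethylsilyloxy)but-3-enoyl] ester of 20 | C=C[C@](C)(O[Si](CC)(CC)CC)C(=O)O[C@@H]1C[C@]2(C)CCC=C(C(=O)OC)[C@@H](O2)[C@H]2OC(=O)C[C@@H]21 | intermediate
31 | C11 dimethylaminomethyl Mannich base of 30, C11 epimers (formed in the flask) | C=C[C@](C)(O[Si](CC)(CC)CC)C(=O)O[C@@H]1C[C@]2(C)CCC=C(C(=O)OC)[C@@H](O2)[C@H]2OC(=O)C(CN(C)C)[C@@H]21 | intermediate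
32 | trimethylammonium iodide of 31 (formed in the flask) | [I-].C=C[C@](C)(O[Si](CC)(CC)CC)C(=O)O[C@@H]1C[C@]2(C)CCC=C(C(=O)OC)[C@@H](O2)[C@H]2OC(=O)C(C[N+](C)(C)C)[C@@H]21 | intermediate
33 | O-triethylsilyl ether of the target (11(13)-methylene lactone) | C=C[C@](C)(O[Si](CC)(CC)CC)C(=O)O[C@@H]1C[C@]2(C)CCC=C(C(=O)OC)[C@@H](O2)[C@H]2OC(=O)C(=C)[C@@H]21 | intermediate
34 | CNP0325750.1: (5R,6S,7R,8R,10S)-5,10-epoxy 12,6-lactone, C4 methyl ester, 8-O-[(S)-2-hydroxy-2-methylbut-3-enoyl], 11(13)-methylene | C=C[C@](C)(O)C(=O)O[C@@H]1C[C@]2(C)CCC=C(C(=O)OC)[C@@H](O2)[C@H]2OC(=O)C(=C)[C@@H]21 | target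

**Count**

Total: 18 steps. Longest linear sequence: 13 steps (steps 1, 2, 4–11, 16–18).

**Steps most likely to fail**

Step 4. The diyl may fragment through the other chair, so that the enoate instead of the enol ether emerges ring-trans; some C5–C6 scission or Cope material may accompany it. The fallback sets out from photoadduct 7 and returns at keto lactone 17.
- The thermolysis product, the ring-trans-enoate triene carbonate F1, is treated with PhSH (0.2 equiv) and AIBN in benzene at 80 °C. Reversible thiyl-radical addition relieves the strained enoate and should give the all-ring-cis triene carbonate F2.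
- F2 is taken through steps 5–9 unchanged: all-cis diol F3, hydroxy lactone F4, silyl ether F5, lithium carboxylate F6, hydroxy ester F7, hydrazone ester F8, diazoacetate F9 and the C8-epimeric cyclopropane lactone F10.
- The tether argument for C7 does not depend on the enol-ether geometry, because H6 still eclipses the alkene. The acid of step 10 erases C8 and F10 gives 17, which continues to 19 in the same flask.

Step 9. The carbenoid may insert into the activated C5–H bond, form an ylide with a neighbouring ether oxygen or dimerise instead of adding to the enol ether. The fallback sets out from 13 and returns at 17.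
- Bromoacetyl bromide and pyridine (CH2Cl2, −40 °C) give the O6 bromoacetate F11; NaI in acetone gives the O6 iodoacetate F12.
- Iodine-atom-transfer radical cyclisation ((Bu3Sn)2 cat., hν, benzene, 80 °C) adds the electrophilic ester radical 5-exo to C7 under the same tether control. The alpha-alkoxy radical takes up iodine to give the alpha-iodo ether lactone F13.
- Aqueous NaHCO3 work-up hydrolyses F13 to 17, which then enters the acid treatment of step 10.

Step 10. The C10 cation may be diverted (alkene isomers, participation of the lactone or ketone enol), or the beta-acyloxy ketone may lose the lactone oxygen before the slow ether closure. The fallback sets out from 16 and returns at 19.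
- The events are separated: 0.5 M HCl in THF at 0 °C opens only the cyclopropane and gives 17, and HF·pyridine gives 18.
- Alkoxymercuration with Hg(OCOCF3)2 (CH2Cl2–MeCN, 0 °C) then closes the ether by anti addition of O5 and mercury across C1=C10, giving the C1 organomercurial trifluoroacetate F14.
- Bu3SnH in PhMe at 20 °C removes mercury and gives 19.

Further compounds
F1 | step 4 | triene carbonate with ring-trans C3=C4 and ring-cis C7=C8 | CO\C1=C\[C@@H]2OC(=O)O[C@@H]2/C(C(=O)OC)=C/C/C=C(C)\C1
F2 | step 4 | all-ring-cis triene carbonate | CO\C1=C\[C@@H]2OC(=O)O[C@@H]2/C(C(=O)OC)=C\C/C=C(C)\C1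
F3 | step 4 | all-cis triene 5,6-diol | CO\C1=C\[C@H](O)[C@H](O)/C(C(=O)OC)=C\C/C=C(C)\C1
F4 | step 4 | all-cis 5-hydroxy C15→O6 lactone | CO\C1=C\[C@@H]2OC(=O)/C(=C/C/C=C(C)\C1)[C@H]2O
F5 | step 4 | O5-TBS ether of F4 | CO\C1=C\[C@@H]2OC(=O)/C(=C/C/C=C(C)\C1)[C@H]2O[Si](C)(C)C(C)(C)C
F6 | step 4 | lithium carboxylate from F5 | [Li+].CO\C1=C\[C@H](O)[C@H](O[Si](C)(C)C(C)(C)C)/C(C(=O)[O-])=C\C/C=C(C)\C1
F7 | step 4 | all-cis 6-hydroxy-5-silyloxy methyl ester | CO\C1=C\[C@H](O)[C@H](O[Si](C)(C)C(C)(C)C)/C(C(=O)OC)=C\C/C=C(C)\C1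
F8 | step 4 | O6 glyoxylate tosylhydrazone of F7 | CO\C1=C\[C@H](OC(=O)C=NNS(=O)(=O)c2ccc(C)cc2)[C@H](O[Si](C)(C)C(C)(C)C)/C(C(=O)OC)=C\C/C=C(C)\C1
F9 | step 4 | O6 diazoacetate of F7 | CO\C1=C\[C@H](OC(=O)C=[N+]=[N-])[C@H](O[Si](C)(C)C(C)(C)C)/C(C(=O)OC)=C\C/C=C(C)\C1
F10 | step 4 | C8 epimer of cyclopropane lactone 16 | CO[C@]12C/C(C)=C\C/C=C(C(=O)OC)\[C@@H](O[Si](C)(C)C(C)(C)C)[C@H]3OC(=O)[C@H]1[C@H]23
F11 | step 9 | O6 bromoacetate of 13 | CO/C1=C\[C@H](OC(=O)CBr)[C@H](O[Si](C)(C)C(C)(C)C)/C(C(=O)OC)=C\C/C=C(C)\C1
F12 | step 9 | O6 iodoacetate of 13 | CO/C1=C\[C@H](OC(=O)CI)[C@H](O[Si](C)(C)C(C)(C)C)/C(C(=O)OC)=C\C/C=C(C)\C1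
F13 | step 9 | 8-iodo-8-methoxy 12,6-lactone (C8 epimers) | COC1(I)C/C(C)=C\C/C=C(C(=O)OC)\[C@@H](O[Si](C)(C)C(C)(C)C)[C@H]2OC(=O)C[C@H]12
F14 | step 10 | C1 trifluoroacetoxymercurio derivative of 19 | O=C1C[C@]2(C)[C@H]([Hg]OC(=O)C(F)(F)F)CC=C(C(=O)OC)[C@@H](O2)[C@H]2OC(=O)C[C@@H]21
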